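Ring A is a resorcinol whose only C–H (C2) sits between the two oxygenated carbons C1 and C3, while C4, C5 and C6 carry benzyl, phenethyl and benzyl groups. That pattern is cut at C1–C2 and C1–C6. C1 is supplied by carbon monoxide and C2–C6 by an acyclic tertiary 3-acetoxy-1,4-enyne with a terminal alkyne (C2≡C3), the ester on C4 and an E-trisubstituted C5=C6 alkene. One rhodium-catalysed carbonylative (5+1) benzannulation moves the acetate to C3, closes ring A and leaves the two oxygens differentiated (free OH at C1, OAc at C3), so methylation needs no selectivity. All phenols travel as benzyl ethers.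

Key step: step 9

Assumption: the trivial name is read as the bibenzyl (3,3'-dihydroxy-2,6-bis(p-hydroxybenzyl)-5-methoxybibenzyl); the SMILES string defines the target, which is achiral.

Numbering used throughout for ring A: C1 (OMe), C2 (H), C3 (OH), C4 (p-hydroxybenzyl), C5 (3-hydroxyphenethyl), C6 (p-hydroxybenzyl). Apart from the methyl group, C1/C3 and C4/C6 are related by a plane through C2 and C5, so methylating either oxygen gives the same compound.

Design notes:
- The enyne alkene must be E, with the C6 benzyl group pointing away from C4, so that H occupies the inner position at the closing terminus.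
- The acetate is kept because it can be placed on the crowded tertiary alkoxide in the flask.
- The enolisable benzyl ketone is alkynylated with lanthanum assistance.

Step 1
Reactants: 1 2-(3-hydroxyphenyl)ethanol
Product: 2 2-[3-(benzyloxy)phenyl]ethanol
Conditions: BnBr, K2CO3, acetone, reflux
Reagents that add atoms: benzyl bromide, BrCc1ccccc1
Why: Williamson ether synthesis; K2CO3 deprotonates only the phenol, which is far more acidic than the primary alcohol, so benzylation should be confined to the aryl oxygen.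

Step 2
Reactants: 2 2-[3-(benzyloxy)phenyl]ethanol
Product: 3 1-(benzyloxy)-3-(2-bromoethyl)benzene
Conditions: CBr4, PPh3, CH2Cl2, 0 °C to rt
Reagents that add atoms: tetrabromomethane, BrC(Br)(Br)Br
Why: Appel reaction; the primary alcohol is activated as an alkoxyphosphonium ion and displaced by bromide under neutral conditions that spare the benzyl ether and should avoid elimination to the styrene.

Step 3
Reactants: 4 propargyl alcohol; 5 4-(benzyloxy)benzyl chloride
Product: 7 4-[4-(benzyloxy)phenyl]but-2-yn-1-ol, via propargyl alcohol dimagnesium salt 6 (not isolated)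
Conditions: EtMgBr (2.1 equiv), THF, 0 °C to rt; CuI (10 mol %), then 5, 60 °C; aq NH4Cl
Reagents that add atoms: none
Why: Copper-catalysed coupling of an alkynyl Grignard reagent with a benzylic halide; double deprotonation masks the hydroxyl as a poorly nucleophilic magnesium alkoxide, so the activated benzylic chloride should be displaced only by the alkynyl carbon.

Step 4
Reactants: 3 1-(benzyloxy)-3-(2-bromoethyl)benzene; 7 4-[4-(benzyloxy)phenyl]but-2-yn-1-ol
Product: 10 (2E)-4-[4-(benzyloxy)phenyl]-2-{2-[3-(benzyloxy)phenyl]ethyl}but-2-en-1-ol, via phenethyl Grignard reagent 8 (not isolated), via oxamagnesacycle 9 (not isolated)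
Conditions: 3, Mg, Et2O, reflux (gives 8, 3 equiv); 7, CuI (20 mol %), Et2O–toluene, 0 °C to rt; aq NH4Cl
Reagents that add atoms: none
Why: Copper-catalysed anti-carbomagnesiation of a propargylic alkoxide; the alkoxide steers the alkyl group to the proximal alkyne carbon and magnesium to the distal one inside a five-membered chelate that forces CH2O and Mg to be cis, so protonation should give the E alkene with CH2OH trans to the benzyl group.

Step 5
Reactants: 10 (2E)-4-[4-(benzyloxy)phenyl]-2-{2-[3-(benzyloxy)phenyl]ethyl}but-2-en-1-ol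
Product: 11 (2E)-4-[4-(benzyloxy)phenyl]-2-{2-[3-(benzyloxy)phenyl]ethyl}but-2-enal
Conditions: activated MnO2 (excess), CH2Cl2, rt
Reagents that add atoms: none
Why: MnO2 oxidation of an allylic alcohol; the neutral heterogeneous oxidant stops at the aldehyde and should neither disturb the E geometry (the preferred one for a 2-alkyl enal) nor move the alkene toward the arene.

Step 6
Reactants: 11 (2E)-4-[4-(benzyloxy)phenyl]-2-{2-[3-(benzyloxy)phenyl]ethyl}but-2-enal; 5 4-(benzyloxy)benzyl chloride
Product: 13 (3E)-1,5-bis[4-(benzyloxy)phenyl]-3-{2-[3-(benzyloxy)phenyl]ethyl}pent-3-en-2-ol (racemic), via benzylic Grignard reagent 12 (not isolated)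
Conditions: 5, Mg (excess), THF, 0 °C, slow addition at high dilution (gives 12); 11, THF, −78 to 0 °C; aq NH4Cl
Reagents that add atoms: none
Why: Grignard 1,2-addition to an enal; the benzylic reagent, made cold and dilute to limit Wurtz coupling, attacks the aldehyde carbon, and the new carbinol centre is formed without control (racemic) and erased in step 7.

Step 7
Reactants: 13 (3E)-1,5-bis[4-(benzyloxy)phenyl]-3-{2-[3-(benzyloxy)phenyl]ethyl}pent-3-en-2-ol
Product: 14 (3E)-1,5-bis[4-(benzyloxy)phenyl]-3-{2-[3-(benzyloxy)phenyl]ethyl}pent-3-en-2-one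
Conditions: Dess–Martin periodinane, CH2Cl2, 0 °C to rt
Reagents that add atoms: none
Why: Dess–Martin oxidation; a mild, base-free conversion of the secondary allylic alcohol into the enone that should avoid enolisation at the benzylic alpha-CH2 and migration of the skipped alkene.

Step 8
Reactants: 14 (3E)-1,5-bis[4-(benzyloxy)phenyl]-3-{2-[3-(benzyloxy)phenyl]ethyl}pent-3-en-2-one; 15 ethynylmagnesium bromide
Product: 17 (4E)-3-[4-(benzyloxy)benzyl]-6-[4-(benzyloxy)phenyl]-4-{2-[3-(benzyloxy)phenyl]ethyl}hex-4-en-1-yn-3-yl acetate (racemic), via tertiary bromomagnesium alkoxide 16 (not isolated)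
Conditions: LaCl3·2LiCl (1 equiv), 15 (3 equiv), THF, 0 °C; then Ac2O (excess), DMAP (cat.), 0 °C to rt; chromatography on Et3N-washed silica
Reagents that add atoms: acetic anhydride, CC(=O)OC(C)=O
Why: Lanthanide-assisted alkynyl Grignard 1,2-addition followed by in-flask O-acylation; LaCl3·2LiCl raises carbonyl electrophilicity and tempers basicity so that addition should outrun enolisation of the benzyl ketone, trapping the alkoxide avoids handling the ionisable tertiary alcohol, and the quaternary centre forms racemic and disappears on aromatisation.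

Step 9
Reactants: 17 (4E)-3-[4-(benzyloxy)benzyl]-6-[4-(benzyloxy)phenyl]-4-{2-[3-(benzyloxy)phenyl]ethyl}hex-4-en-1-yn-3-yl acetate; 18 carbon monoxide
Product: 20 2,4-bis[4-(benzyloxy)benzyl]-3-{2-[3-(benzyloxy)phenyl]ethyl}-5-hydroxyphenyl acetate, via cyclohexadienone 19 (not isolated)
Conditions: [Rh(CO)2Cl]2 (5 mol %), CO (80 atm, autoclave), CH2Cl2, 80 °C
Reagents that add atoms: none
Why: Monovalent rhodium binds the terminal alkyne, the acetate carbonyl oxygen attacks C3 to form a dioxolenium ion, and its opening transfers the ester from C4 to C3 and leaves a rhodium carbene at C2 that is conjugated through C3=C4 with the C5=C6 alkene. Ring A closes in a (5+1) mode: a 6π-type closure gives a rhodacyclohexadiene bonded to C2 and C6 (equivalently, CO capture gives a dienylketene that electrocyclises), CO inserts, and reductive elimination forms C1–C2 and C1–C6 to give dienone 19, whose C6–H moves to oxygen to deliver phenol 20. The closest known reaction type is the rhodium-catalysed carbonylative (5+1) cycloaddition of terminal 3-acyloxy-1,4-enynes to resorcinol monoesters, and the tertiary carbinol ester used here lies at the demanding end of that substrate class. No stereocentre survives, since the racemic C4 centre becomes sp2 and the transient C6 centre of 19 is lost on tautomerisation. The step needs 1,2- rather than 1,3-acyloxy migration (the latter leads through an allenyl acetate to a cyclopentenone) and CO capture rather than Rautenstrauch-type five-ring closure; the unsubstituted alkyne terminus favours the 1,2-shift and high CO pressure favours carbonylation. The E alkene puts H and not the benzyl group on the inner side of C6, which keeps the closing terminus accessible and supplies the hydrogen needed for aromatisation.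

Step 10
Reactants: 20 2,4-bis[4-(benzyloxy)benzyl]-3-{2-[3-(benzyloxy)phenyl]ethyl}-5-hydroxyphenyl acetate
Product: 22 2,4-bis[4-(benzyloxy)benzyl]-3-{2-[3-(benzyloxy)phenyl]ethyl}-5-methoxyphenol, via methyl ether acetate 21 (not isolated)
Conditions: MeI (3 equiv), K2CO3, acetone, rt; filter and strip all volatiles (removes MeI); K2CO3 (cat.), MeOH–THF, rt
Reagents that add atoms: iodomethane, CI
Why: Williamson methylation of the only free phenol (C1–OH) followed, once MeI has been removed so that the second oxygen cannot be alkylated, by K2CO3-catalysed transesterification of the aryl acetate with methanol, both operations leaving the benzyl ethers untouched.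

Step 11
Reactants: 22 2,4-bis[4-(benzyloxy)benzyl]-3-{2-[3-(benzyloxy)phenyl]ethyl}-5-methoxyphenol
Product: 23 3,3'-dihydroxy-2,6-bis(p-hydroxybenzyl)-5-methoxybibenzyl
Conditions: H2 (1 atm), Pd/C (10 wt %), EtOAc–MeOH, rt
Reagents that add atoms: none
Why: Catalytic hydrogenolysis; the three O-benzyl C–O bonds are cleaved over Pd/C, while the diarylmethane and bibenzyl C–C bonds, the methyl ether and the arenes should be inert at one atmosphere of hydrogen.

Compound list
1 | 2-(3-hydroxyphenyl)ethanol | OCCc1cccc(O)c1 | starting material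
2 | 2-[3-(benzyloxy)phenyl]ethanol | OCCc1cccc(OCc2ccccc2)c1 | intermediate
3 | 1-(benzyloxy)-3-(2-bromoethyl)benzene | BrCCc1cccc(OCc2ccccc2)c1 | intermediate
4 | propargyl alcohol (prop-2-yn-1-ol) | OCC#C | starting material
5 | 4-(benzyloxy)benzyl chloride | ClCc1ccc(OCc2ccccc2)cc1 | starting material
6 | propargyl alcohol dimagnesium salt (O- and C-bromomagnesio) | Br[Mg]OCC#C[Mg]Br | intermediate
7 | 4-[4-(benzyloxy)phenyl]but-2-yn-1-ol | OCC#CCc1ccc(OCc2ccccc2)cc1 | intermediate
8 | 2-[3-(benzyloxy)phenyl]ethylmagnesium bromide | Br[Mg]CCc1cccc(OCc2ccccc2)c1 | intermediate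
9 | 3-[4-(benzyloxy)benzyl]-4-{2-[3-(benzyloxy)phenyl]ethyl}-2,5-dihydro-1,2-oxamagnesole (cyclic alkenylmagnesium alkoxide) | C1O[Mg]C(Cc2ccc(OCc3ccccc3)cc2)=C1CCc1cccc(OCc2ccccc2)c1 | intermediate
10 | (2E)-4-[4-(benzyloxy)phenyl]-2-{2-[3-(benzyloxy)phenyl]ethyl}but-2-en-1-ol | OC/C(CCc1cccc(OCc2ccccc2)c1)=C/Cc1ccc(OCc2ccccc2)cc1 | intermediate
11 | (2E)-4-[4-(benzyloxy)phenyl]-2-{2-[3-(benzyloxy)phenyl]ethyl}but-2-enal | O=C/C(CCc1cccc(OCc2ccccc2)c1)=C/Cc1ccc(OCc2ccccc2)cc1 | intermediate
12 | 4-(benzyloxy)benzylmagnesium chloride | Cl[Mg]Cc1ccc(OCc2ccccc2)cc1 | intermediate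
13 | (3E)-1,5-bis[4-(benzyloxy)phenyl]-3-{2-[3-(benzyloxy)phenyl]ethyl}pent-3-en-2-ol (racemic) | OC(Cc1ccc(OCc2ccccc2)cc1)/C(CCc1cccc(OCc2ccccc2)c1)=C/Cc1ccc(OCc2ccccc2)cc1 | intermediate
14 | (3E)-1,5-bis[4-(benzyloxy)phenyl]-3-{2-[3-(benzyloxy)phenyl]ethyl}pent-3-en-2-one | O=C(Cc1ccc(OCc2ccccc2)cc1)/C(CCc1cccc(OCc2ccccc2)c1)=C/Cc1ccc(OCc2ccccc2)cc1 | intermediate
15 | ethynylmagnesium bromide | C#C[Mg]Br | starting material
16 | bromomagnesium (4E)-3-[4-(benzyloxy)benzyl]-6-[4-(benzyloxy)phenyl]-4-{2-[3-(benzyloxy)phenyl]ethyl}hex-4-en-1-yn-3-olate (racemic) | C#CC(O[Mg]Br)(Cc1ccc(OCc2ccccc2)cc1)/C(CCc1cccc(OCc2ccccc2)c1)=C/Cc1ccc(OCc2ccccc2)cc1 | intermediate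
17 | (4E)-3-[4-(benzyloxy)benzyl]-6-[4-(benzyloxy)phenyl]-4-{2-[3-(benzyloxy)phenyl]ethyl}hex-4-en-1-yn-3-yl acetate (racemic) | C#CC(OC(C)=O)(Cc1ccc(OCc2ccccc2)cc1)/C(CCc1cccc(OCc2ccccc2)c1)=C/Cc1ccc(OCc2ccccc2)cc1 | intermediate
18 | carbon monoxide | [C-]#[O+] | starting material
19 | 4,6-bis[4-(benzyloxy)benzyl]-5-{2-[3-(benzyloxy)phenyl]ethyl}-3-oxocyclohexa-1,5-dien-1-yl acetate (racemic) | CC(=O)OC1=CC(=O)C(Cc2ccc(OCc3ccccc3)cc2)C(CCc2cccc(OCc3ccccc3)c2)=C1Cc1ccc(OCc2ccccc2)cc1 | intermediate
20 | 2,4-bis[4-(benzyloxy)benzyl]-3-{2-[3-(benzyloxy)phenyl]ethyl}-5-hydroxyphenyl acetate | CC(=O)Oc1cc(O)c(Cc2ccc(OCc3ccccc3)cc2)c(CCc2cccc(OCc3ccccc3)c2)c1Cc1ccc(OCc2ccccc2)cc1 | intermediate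
21 | 2,4-bis[4-(benzyloxy)benzyl]-3-{2-[3-(benzyloxy)phenyl]ethyl}-5-methoxyphenyl acetate | CC(=O)Oc1cc(OC)c(Cc2ccc(OCc3ccccc3)cc2)c(CCc2cccc(OCc3ccccc3)c2)c1Cc1ccc(OCc2ccccc2)cc1 | intermediate
22 | 2,4-bis[4-(benzyloxy)benzyl]-3-{2-[3-(benzyloxy)phenyl]ethyl}-5-methoxyphenol | COc1cc(O)c(Cc2ccc(OCc3ccccc3)cc2)c(CCc2cccc(OCc3ccccc3)c2)c1Cc1ccc(OCc2ccccc2)cc1 | intermediate
23 | 3,3'-dihydroxy-2,6-bis(p-hydroxybenzyl)-5-methoxybibenzyl | COc1cc(O)c(Cc2ccc(O)cc2)c(CCc2cccc(O)c2)c1Cc1ccc(O)cc1 | target

Total step count: 11.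
Longest linear sequence: 10 steps (1 → 2 → 3 → 10 → 11 → 13 → 14 → 17 → 20 → 22 → 23). Step 3 runs in parallel.

Steps most likely to fail

**Step 9.** The crowded tertiary, allylic and propargylic ester may ionise and lose acetic acid toward the benzylic CH2. The ester may migrate 1,3 instead of 1,2. The vinylcarbene may also close to a five-membered ring before CO is taken up. The fallback gives up ring construction and decorates a preformed arene. It sets out from bromide 3 (through Grignard reagent 8) and chloride 5 and comes back at target 23. Commercial 3-bromo-5-methoxyphenol would be benzylated (BnBr, K2CO3, acetone) to 1-(benzyloxy)-3-bromo-5-methoxybenzene F1. Kumada–Corriu coupling of F1 with 8 under PdCl2(dppf) should give 1-(benzyloxy)-3-{2-[3-(benzyloxy)phenyl]ethyl}-5-methoxybenzene F2. Two equivalents of N-bromosuccinimide in MeCN at 0 °C should brominate ring A, the most electron-rich arene. Attack is expected at the two positions that flank the tether, each para to one oxygen, giving 1-(benzyloxy)-2,4-dibromo-3-{2-[3-(benzyloxy)phenyl]ethyl}-5-methoxybenzene F3. Zinc insertion into 5 (Zn, LiCl, THF) would provide 4-(benzyloxy)benzylzinc chloride F4. A double Negishi coupling of F3 with F4 (Pd(OAc)2, SPhos, THF) should give 1-(benzyloxy)-2,4-bis[4-(benzyloxy)benzyl]-3-{2-[3-(benzyloxy)phenyl]ethyl}-5-methoxybenzene F5. Hydrogenolysis of its four benzyl ethers under the conditions of step 11 leads to 23.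

**Step 4.** Carbometalation by a primary alkyl Grignard reagent that carries beta-hydrogens may be sluggish or regiochemically imperfect on an internal alkyne. Base-induced propargyl-to-allene isomerisation at the doubly activated CH2 may compete. The fallback separates the stereodefining event from the C–C bond formation. It sets out from alkynol 7 and comes back at allylic alcohol 10. Hydroxyl-directed trans-hydrostannation (Bu3SnH, [Cp*RuCl]4 cat., CH2Cl2, rt) should place tin on the proximal carbon and give (2Z)-4-[4-(benzyloxy)phenyl]-2-(tributylstannyl)but-2-en-1-ol F6. Tin–iodine exchange with I2 in CH2Cl2 at 0 °C proceeds with retention to (2Z)-4-[4-(benzyloxy)phenyl]-2-iodobut-2-en-1-ol F7. Bromide 3 would be converted with Zn and LiCl in THF into 2-[3-(benzyloxy)phenyl]ethylzinc bromide F8. Negishi coupling of F7 with excess F8 under PdCl2(dppf) should then give 10 with retention of geometry.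

**Step 8.** The benzyl ketone may be enolised instead of attacked, and acylation of the hindered alkoxide may be incomplete. The fallback reverses the order in which the two carbon groups reach the carbinol carbon, so that the last addition meets a ketone without alpha-hydrogens. It sets out from enal 11 and comes back at acetate 17. Commercial lithium (trimethylsilyl)acetylide in THF at −78 °C should add to 11 to give (4E)-6-[4-(benzyloxy)phenyl]-4-{2-[3-(benzyloxy)phenyl]ethyl}-1-(trimethylsilyl)hex-4-en-1-yn-3-ol F9. MnO2 in CH2Cl2 oxidises this doubly activated alcohol to (4E)-6-[4-(benzyloxy)phenyl]-4-{2-[3-(benzyloxy)phenyl]ethyl}-1-(trimethylsilyl)hex-4-en-1-yn-3-one F10. Grignard reagent 12 adds 1,2 at −78 °C, the silyl cap removing the acidic alkyne hydrogen and shielding the alkyne terminus. This gives chloromagnesium (4E)-3-[4-(benzyloxy)benzyl]-6-[4-(benzyloxy)phenyl]-4-{2-[3-(benzyloxy)phenyl]ethyl}-1-(trimethylsilyl)hex-4-en-1-yn-3-olate F11. F11 is acetylated in the flask (Ac2O, DMAP) to (4E)-3-[4-(benzyloxy)benzyl]-6-[4-(benzyloxy)phenyl]-4-{2-[3-(benzyloxy)phenyl]ethyl}-1-(trimethylsilyl)hex-4-en-1-yn-3-yl acetate F12. Protodesilylation with Bu4NF buffered by AcOH in THF at 0 °C should then release 17 without touching the tertiary acetate.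

Further compounds
F1 | step 9 | 1-(benzyloxy)-3-bromo-5-methoxybenzene | COc1cc(Br)cc(OCc2ccccc2)c1
F2 | step 9 | 1-(benzyloxy)-3-{2-[3-(benzyloxy)phenyl]ethyl}-5-methoxybenzene | COc1cc(CCc2cccc(OCc3ccccc3)c2)cc(OCc2ccccc2)c1
F3 | step 9 | 1-(benzyloxy)-2,4-dibromo-3-{2-[3-(benzyloxy)phenyl]ethyl}-5-methoxybenzene | COc1cc(OCc2ccccc2)c(Br)c(CCc2cccc(OCc3ccccc3)c2)c1Br
F4 | step 9 | 4-(benzyloxy)benzylzinc chloride | Cl[Zn]Cc1ccc(OCc2ccccc2)cc1
F5 | step 9 | 1-(benzyloxy)-2,4-bis[4-(benzyloxy)benzyl]-3-{2-[3-(benzyloxy)phenyl]ethyl}-5-methoxybenzene | COc1cc(OCc2ccccc2)c(Cc2ccc(OCc3ccccc3)cc2)c(CCc2cccc(OCc3ccccc3)c2)c1Cc1ccc(OCc2ccccc2)cc1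
F6 | step 4 | (2Z)-4-[4-(benzyloxy)phenyl]-2-(tributylstannyl)but-2-en-1-ol | OC/C([Sn](CCCC)(CCCC)CCCC)=C/Cc1ccc(OCc2ccccc2)cc1
F7 | step 4 | (2Z)-4-[4-(benzyloxy)phenyl]-2-iodobut-2-en-1-ol | OC/C(I)=C/Cc1ccc(OCc2ccccc2)cc1
F8 | step 4 | 2-[3-(benzyloxy)phenyl]ethylzinc bromide | Br[Zn]CCc1cccc(OCc2ccccc2)c1
F9 | step 8 | (4E)-6-[4-(benzyloxy)phenyl]-4-{2-[3-(benzyloxy)phenyl]ethyl}-1-(trimethylsilyl)hex-4-en-1-yn-3-ol (racemic) | C[Si](C)(C)C#CC(O)/C(CCc1cccc(OCc2ccccc2)c1)=C/Cc1ccc(OCc2ccccc2)cc1
F10 | step 8 | (4E)-6-[4-(benzyloxy)phenyl]-4-{2-[3-(benzyloxy)phenyl]ethyl}-1-(trimethylsilyl)hex-4-en-1-yn-3-one | C[Si](C)(C)C#CC(=O)/C(CCc1cccc(OCc2ccccc2)c1)=C/Cc1ccc(OCc2ccccc2)cc1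
F11 | step 8 | chloromagnesium (4E)-3-[4-(benzyloxy)benzyl]-6-[4-(benzyloxy)phenyl]-4-{2-[3-(benzyloxy)phenyl]ethyl}-1-(trimethylsilyl)hex-4-en-1-yn-3-olate (racemic) | C[Si](C)(C)C#CC(O[Mg]Cl)(Cc1ccc(OCc2ccccc2)cc1)/C(CCc1cccc(OCc2ccccc2)c1)=C/Cc1ccc(OCc2ccccc2)cc1
F12 | step 8 | (4E)-3-[4-(benzyloxy)benzyl]-6-[4-(benzyloxy)phenyl]-4-{2-[3-(benzyloxy)phenyl]ethyl}-1-(trimethylsilyl)hex-4-en-1-yn-3-yl acetate (racemic) | C[Si](C)(C)C#CC(OC(C)=O)(Cc1ccc(OCc2ccccc2)cc1)/C(CCc1cccc(OCc2ccccc2)c1)=C/Cc1ccc(OCc2ccccc2)cc1
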